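**Strategy.** The route rests on cutting the C3–C4 bond of the ten-membered carbocycle (ring A, C1–C10). A Nozaki–Hiyama–Kishi reaction joins the Z-alkenyl iodide at C4 to the aldehyde at C3, which in one operation closes ring A, creates the C3 carbinol and keeps the Z C4=C5 geometry. The step exploits the allylic carbinol C3 beside the methyl-bearing C4 of the C4=C5 alkene, with the two Z alkenes and the cis-fused lactone (ring B: O, C6, C7, C11, C12) bending the chain. The precursor is the open-chain iodo aldehyde that already holds ring B, C8 (OTBS) and C9 (OPMB) from diethyl L-tartrate and the Z C1=C10 alkene.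

Key step: step 18

Remarks on the chemistry (assumptions):
- Germacrane locants are used: ring A = C1–C10 (C14 on C10, C15 on C4); ring B = O, C6, C7, C11, C12; C13 is the exocyclic methylene. The tartrate carbinol carbons become C8 and C9, its ester carbons C7 and C10.
- TBS = tert-butyldimethylsilyl, PMB = 4-methoxybenzyl, Piv = 2,2-dimethylpropanoyl.
- (3-Bromopropoxy)(tert-butyl)dimethylsilane 9 is taken as a commercial reagent.
- The non-stabilised ylide is used before the acrylate unit of ring B exists, because it would add to that unit.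
- The CIP label at C6 changes from R to S when iodine is lost, and that at C7 from S to R when the C8 silyl ether is cleaved. These are priority changes only; no centre is inverted.

Step 1
Reactants: 1 diethyl L-tartrate
Product: 3 diethyl (2R,3R)-2-hydroxy-3-(PMB-oxy)butanedioate, via stannylene acetal 2 (not isolated)
Conditions: Bu2SnO, toluene, reflux (Dean–Stark); then 4-methoxybenzyl chloride, CsF, DMF, rt
Reagents that add atoms: 4-methoxybenzyl chloride, COc1ccc(CCl)cc1
Why: Mono-O-alkylation of a diol through its dibutylstannylene acetal should stop after one ether, and the C2 symmetry of the tartrate makes both hydroxyls equivalent, so the two carbinol centres are carried over unchanged.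

Step 2
Reactants: 3 diethyl (2R,3R)-2-hydroxy-3-(PMB-oxy)butanedioate
Product: 4 ethyl (2R,3S)-3,4-dihydroxy-2-(PMB-oxy)butanoate
Conditions: BH3·SMe2, NaBH4 (5 mol%), THF, 0 °C to rt; MeOH quench
Reagents that add atoms: none
Why: Hydroxyl-directed borane reduction of an α-hydroxy ester: the free hydroxyl forms an alkoxyborane that delivers hydride through a five-membered chelate only to the neighbouring ester, so the ester beside the PMB ether (future C10) should survive and no stereocentre is touched.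

Step 3
Reactants: 4 ethyl (2R,3S)-3,4-dihydroxy-2-(PMB-oxy)butanoate
Product: 5 ethyl (2R,3S)-3-hydroxy-2-(PMB-oxy)-4-(pivaloyloxy)butanoate
Conditions: PivCl, pyridine, CH2Cl2, −20 to 0 °C
Reagents that add atoms: pivaloyl chloride, CC(C)(C)C(Cl)=O
Why: Acylation with a bulky acyl chloride is selective for the primary hydroxyl (future C7 oxygen) over the hindered secondary one.

Step 4
Reactants: 5 ethyl (2R,3S)-3-hydroxy-2-(PMB-oxy)-4-(pivaloyloxy)butanoate
Product: 6 ethyl (2R,3S)-2-(PMB-oxy)-4-(pivaloyloxy)-3-(TBS-oxy)butanoate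
Conditions: TBSOTf, 2,6-lutidine, CH2Cl2, −78 to 0 °C
Reagents that add atoms: tert-butyldimethylsilyl triflate, CC(C)(C)[Si](C)(C)OS(=O)(=O)C(F)(F)F
Why: Silylation of a secondary alcohol with a silyl triflate and a hindered base is reliable and fixes the C8 oxygen as the robust silyl ether that lasts to the final step.

Step 5
Reactants: 6 ethyl (2R,3S)-2-(PMB-oxy)-4-(pivaloyloxy)-3-(TBS-oxy)butanoate
Product: 7 (2R,3S)-N-methoxy-N-methyl-2-(PMB-oxy)-4-(pivaloyloxy)-3-(TBS-oxy)butanamide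
Conditions: MeNHOMe·HCl, iPrMgCl, THF, −20 °C
Reagents that add atoms: N,O-dimethylhydroxylamine hydrochloride, CNOC.Cl
Why: Weinreb amide formation by aminolysis with the magnesium amide should take the activated α-alkoxy ethyl ester in preference to the hindered pivalate and, at low temperature, leave the α-centre intact.

Step 6
Reactants: 7 (2R,3S)-N-methoxy-N-methyl-2-(PMB-oxy)-4-(pivaloyloxy)-3-(TBS-oxy)butanamide
Product: 8 (2S,3R)-3-(PMB-oxy)-4-oxo-2-(TBS-oxy)pentyl pivalate
Conditions: MeMgBr, THF, −78 to 0 °C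
Reagents that add atoms: methylmagnesium bromide, C[Mg]Br
Why: Weinreb ketone synthesis: the chelated tetrahedral adduct prevents over-addition, so the methyl ketone (C10 with C14) should form cleanly while the pivalate is spared at low temperature.

Step 7
Reactants: 9 (3-bromopropoxy)(tert-butyl)dimethylsilane
Product: 10 [3-(TBS-oxy)propyl]triphenylphosphonium bromide
Conditions: PPh3, MeCN, 80 °C
Reagents that add atoms: triphenylphosphine, c1ccc(cc1)P(c1ccccc1)c1ccccc1
Why: SN2 quaternisation of triphenylphosphine by a primary bromide is a standard way to a Wittig salt.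

Step 8
Reactants: 8 (2S,3R)-3-(PMB-oxy)-4-oxo-2-(TBS-oxy)pentyl pivalate; 10 [3-(TBS-oxy)propyl]triphenylphosphonium bromide
Product: 12 (2S,3S,4Z)-4-methyl-3-(PMB-oxy)-2,7-bis(TBS-oxy)hept-4-en-1-yl pivalate, via phosphorus ylide 11 (not isolated)
Conditions: 10, KN(SiMe3)2, THF, −78 to 0 °C; then 8, −78 °C to rt
Reagents that add atoms: none
Why: Wittig olefination of an α-alkoxy methyl ketone with a salt-free non-stabilised ylide is known to be Z-selective (kinetic oxaphosphetane with the new chain cis to the oxygenated carbon C9), and addition at −78 °C should outrun enolisation so C9 is not epimerised.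

Step 9
Reactants: 12 (2S,3S,4Z)-4-methyl-3-(PMB-oxy)-2,7-bis(TBS-oxy)hept-4-en-1-yl pivalate
Product: 13 (2S,3S,4Z)-4-methyl-3-(PMB-oxy)-2,7-bis(TBS-oxy)hept-4-en-1-ol
Conditions: iBu2AlH, CH2Cl2, −78 °C
Reagents that add atoms: none
Why: Reductive cleavage of the pivalate by the aluminium hydride frees only the C7 hydroxyl, as silyl ethers, the PMB ether and the alkene are inert to it.

Step 10
Reactants: 13 (2S,3S,4Z)-4-methyl-3-(PMB-oxy)-2,7-bis(TBS-oxy)hept-4-en-1-ol
Product: 14 (2R,3S,4Z)-4-methyl-3-(PMB-oxy)-2,7-bis(TBS-oxy)hept-4-enal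
Conditions: Dess–Martin periodinane, NaHCO3, CH2Cl2, 0 °C to rt
Reagents that add atoms: none
Why: Dess–Martin oxidation under buffered, non-basic conditions should give the α-silyloxy aldehyde (C7) without epimerisation at C8.

Step 11
Reactants: 14 (2R,3S,4Z)-4-methyl-3-(PMB-oxy)-2,7-bis(TBS-oxy)hept-4-enal; 15 methyl acrylate
Product: 16 methyl (4S,5S,6Z)-3-hydroxy-6-methyl-2-methylidene-5-(PMB-oxy)-4,9-bis(TBS-oxy)non-6-enoate (both C3 epimers)
Conditions: DABCO, methyl acrylate (excess), MeOH (trace), rt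
Reagents that add atoms: none
Why: Baylis–Hillman reaction of an activated α-oxygenated aldehyde attaches C11–C13; the new carbinol centre needs no control because it is erased in step 12.

Step 12
Reactants: 16 methyl (4S,5S,6Z)-3-hydroxy-6-methyl-2-methylidene-5-(PMB-oxy)-4,9-bis(TBS-oxy)non-6-enoate
Product: 17 methyl (2Z,4S,5S,6Z)-2-(bromomethyl)-6-methyl-5-(PMB-oxy)-4,9-bis(TBS-oxy)nona-2,6-dienoate
Conditions: NBS, Me2S, CH2Cl2, 0 °C; then 16, 0 °C to rt
Reagents that add atoms: N-bromosuccinimide, O=C1CCC(=O)N1Br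
Why: Corey–Kim-type activation of the allylic alcohol as an oxysulfonium salt and SN2′ attack of bromide should give the thermodynamically preferred 2-(bromomethyl) enoate with C8 trans to the ester, the preformed sulfonium reagent leaving the other alkene untouched.

Step 13
Reactants: 18 but-2-yn-1-ol
Product: 20 (2Z)-3-iodobut-2-en-1-ol, via cyclic alkenylalanate 19 (not isolated)
Conditions: NaAlH2(OCH2CH2OMe)2, THF, 0 °C to rt; then I2, THF, −78 to 0 °C
Reagents that add atoms: iodine, II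
Why: Hydroxyl-directed trans-hydroalumination places aluminium on C3 cis to the carbinol carbon in a five-membered alanate, and iododealumination with retention should give only the Z iodide.

Step 14
Reactants: 20 (2Z)-3-iodobut-2-en-1-ol
Product: 21 (2Z)-3-iodobut-2-enal
Conditions: MnO2, CH2Cl2, rt, dark
Reagents that add atoms: none
Why: Allylic oxidation on MnO2 is neutral and heterogeneous, so the Z geometry of the iodo enal should be kept if the product is used promptly.

Step 15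
Reactants: 17 methyl (2Z,4S,5S,6Z)-2-(bromomethyl)-6-methyl-5-(PMB-oxy)-4,9-bis(TBS-oxy)nona-2,6-dienoate; 21 (2Z)-3-iodobut-2-enal
Product: 24 (4S,5R)-5-[(1Z)-2-iodoprop-1-en-1-yl]-3-methylidene-4-[(1S,2S,3Z)-3-methyl-2-(PMB-oxy)-1,6-bis(TBS-oxy)hex-3-en-1-yl]oxolan-2-one, via allylzinc bromide 22 (not isolated), via syn hydroxy ester 23 (not isolated)
Conditions: Zn dust, THF/sat. aq NH4Cl, 0 °C to rt; then PPTS (cat.), CH2Cl2, rt
Reagents that add atoms: none
Why: Zinc-mediated Barbier allylation through a chair (Zimmerman–Traxler) transition state: the allylzinc with C8 cis to the metallated CH2 adds at C7 to give the syn adduct, hence the cis-fused ring B after acyl transfer, and C7 should be set relative to C8 by attack anti to the C8–C9 bond in the conformer whose C8–H eclipses the alkene (minimal allylic 1,3-strain).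

Step 16
Reactants: 24 (4S,5R)-5-[(1Z)-2-iodoprop-1-en-1-yl]-3-methylidene-4-[(1S,2S,3Z)-3-methyl-2-(PMB-oxy)-1,6-bis(TBS-oxy)hex-3-en-1-yl]oxolan-2-one
Product: 25 (4S,5R)-4-[(1S,2S,3Z)-6-hydroxy-3-methyl-2-(PMB-oxy)-1-(TBS-oxy)hex-3-en-1-yl]-5-[(1Z)-2-iodoprop-1-en-1-yl]-3-methylideneoxolan-2-one
Conditions: HF·pyridine, pyridine, THF, 0 °C
Reagents that add atoms: none
Why: Buffered fluoride cleaves the unhindered primary silyl ether at C3 much faster than the secondary one at C8, which sits between two branched carbons.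

Step 17
Reactants: 25 (4S,5R)-4-[(1S,2S,3Z)-6-hydroxy-3-methyl-2-(PMB-oxy)-1-(TBS-oxy)hex-3-en-1-yl]-5-[(1Z)-2-iodoprop-1-en-1-yl]-3-methylideneoxolan-2-one
Product: 26 (3Z,5S,6S)-6-[(2R,3S)-2-[(1Z)-2-iodoprop-1-en-1-yl]-4-methylidene-5-oxooxolan-3-yl]-4-methyl-5-(PMB-oxy)-6-(TBS-oxy)hex-3-enal
Conditions: Dess–Martin periodinane, NaHCO3, CH2Cl2, 0 °C; crude aldehyde used at once
Reagents that add atoms: none
Why: Dess–Martin oxidation under buffered conditions should give the β,γ-unsaturated C3 aldehyde without moving the C1=C10 alkene into conjugation, provided the product is not stored or chromatographed.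

Step 18
Reactants: 26 (3Z,5S,6S)-6-[(2R,3S)-2-[(1Z)-2-iodoprop-1-en-1-yl]-4-methylidene-5-oxooxolan-3-yl]-4-methyl-5-(PMB-oxy)-6-(TBS-oxy)hex-3-enal
Product: 28 (3S,6S,7S,8S,9S,1(10)Z,4Z)-3-hydroxy-9-(PMB-oxy)-8-(TBS-oxy)germacra-1(10),4,11(13)-trien-12,6-olide, via alkenylchromium dichloride 27 (not isolated)
Conditions: CrCl2 (excess), NiCl2 (cat.), degassed DMSO, rt, slow addition of 26 to about 0.002 M
Reagents that add atoms: none
Why: Zerovalent nickel, made from NiCl2 by CrCl2, inserts into the C4–I bond with retention and passes the alkenyl group to trivalent chromium, and alkenylchromium 27 adds to the C3 aldehyde. The closest known reaction type is the Nozaki–Hiyama–Kishi cyclisation of iodoalkenyl aldehydes to medium-ring and macrocyclic allylic alcohols. Ring A closes in the 10-exo-trig mode, the sp2 carbon C4 attacking the carbonyl carbon whose C=O bond stays outside the ring. C3 should be set by the cyclic transition state: the small C3–H lies in the C4=C5 plane toward C6, C2 and C7 leave that plane on the same face because of the short C2 link to the Z C1=C10 alkene, and the chromium-bound oxygen takes the open face, which corresponds to 3S. The step needs chemoselectivity for the C–I bond over the acrylate, lactone and ethers, which the mild organochromium reagent provides, and ring closure over oligomerisation, which high dilution, the two Z alkenes and the cis-fused ring B should secure. The Z geometry at C4=C5 is carried over from 26 because oxidative addition and transmetallation keep the alkene configuration.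

Step 19
Reactants: 28 (3S,6S,7S,8S,9S,1(10)Z,4Z)-3-hydroxy-9-(PMB-oxy)-8-(TBS-oxy)germacra-1(10),4,11(13)-trien-12,6-olide
Product: 29 (3S,6S,7S,8S,9S,1(10)Z,4Z)-3-acetoxy-9-(PMB-oxy)-8-(TBS-oxy)germacra-1(10),4,11(13)-trien-12,6-olide
Conditions: Ac2O, pyridine, DMAP (cat.), CH2Cl2, 0 °C to rt
Reagents that add atoms: acetic anhydride, CC(=O)OC(C)=O
Why: DMAP-catalysed acetylation of the only free hydroxyl proceeds with retention at C3.

Step 20
Reactants: 29 (3S,6S,7S,8S,9S,1(10)Z,4Z)-3-acetoxy-9-(PMB-oxy)-8-(TBS-oxy)germacra-1(10),4,11(13)-trien-12,6-olide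
Product: 30 (3S,6S,7S,8S,9S,1(10)Z,4Z)-3-acetoxy-9-hydroxy-8-(TBS-oxy)germacra-1(10),4,11(13)-trien-12,6-olide
Conditions: DDQ, CH2Cl2/pH 7 buffer, 0 °C
Reagents that add atoms: none
Why: Oxidative cleavage of the PMB ether by DDQ is neutral and should leave the acetate, the silyl ether and the methylene lactone untouched.

Step 21
Reactants: 31 tiglic acid
Product: 32 (2E)-2-methylbut-2-en-1-ol
Conditions: LiAlH4, Et2O, 0 °C to rt
Reagents that add atoms: none
Why: Hydride reduction of the acid gives the allylic alcohol with the E geometry unchanged.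

Step 22
Reactants: 32 (2E)-2-methylbut-2-en-1-ol
Product: 33 [(2R,3R)-2,3-dimethyloxiran-2-yl]methanol
Conditions: Ti(OiPr)4 (cat.), D-(−)-diisopropyl tartrate (cat.), tBuOOH, 4 Å molecular sieves, CH2Cl2, −20 °C
Reagents that add atoms: tert-butyl hydroperoxide, CC(C)(C)OO
Why: Sharpless asymmetric epoxidation: the titanium complex of the D-tartrate ester should deliver oxygen to the alkene face that gives the (2R,3R) epoxide, and the E geometry fixes the two methyl groups cis.

Step 23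
Reactants: 33 [(2R,3R)-2,3-dimethyloxiran-2-yl]methanol
Product: 34 (2S,3R)-2,3-dimethyloxirane-2-carboxylic acid
Conditions: RuCl3 (cat.), NaIO4, MeCN/EtOAc/H2O, rt
Reagents that add atoms: water, O
Why: Catalytic RuO4 oxidation takes a primary epoxy alcohol to the glycidic acid without opening the epoxide; the descriptor at C2 changes by priority only.

Step 24
Reactants: 30 (3S,6S,7S,8S,9S,1(10)Z,4Z)-3-acetoxy-9-hydroxy-8-(TBS-oxy)germacra-1(10),4,11(13)-trien-12,6-olide; 34 (2S,3R)-2,3-dimethyloxirane-2-carboxylic acid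
Product: 36 (3S,6S,7S,8S,9S,1(10)Z,4Z)-3-acetoxy-9-{[(2S,3R)-2,3-dimethyloxiran-2-yl]carbonyloxy}-8-(TBS-oxy)germacra-1(10),4,11(13)-trien-12,6-olide, via mixed anhydride 35 (not isolated)
Conditions: 34, 2,4,6-trichlorobenzoyl chloride, Et3N, toluene, rt; then 30, DMAP, toluene, rt to 40 °C
Reagents that add atoms: none
Why: Yamaguchi esterification activates the hindered tertiary acid as a mixed anhydride that DMAP transfers to the secondary allylic C9 hydroxyl with retention at C9 and at both epoxide carbons.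

Step 25
Reactants: 36 (3S,6S,7S,8S,9S,1(10)Z,4Z)-3-acetoxy-9-{[(2S,3R)-2,3-dimethyloxiran-2-yl]carbonyloxy}-8-(TBS-oxy)germacra-1(10),4,11(13)-trien-12,6-olide
Product: 37 (3S,6S,7R,8S,9S,1(10)Z,4Z)-3-acetoxy-8-hydroxy-9-{[(2S,3R)-2,3-dimethyloxiran-2-yl]carbonyloxy}germacra-1(10),4,11(13)-trien-12,6-olide (target)
Conditions: HF·pyridine, pyridine, THF, 0 °C to rt
Reagents that add atoms: none
Why: Fluoride-mediated desilylation under buffered, weakly acidic conditions should free the C8 hydroxyl without acyl migration, lactone exchange or opening of the electron-poor glycidic ester.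

Compound list
1 | diethyl L-tartrate | CCOC(=O)[C@H](O)[C@@H](O)C(=O)OCC | starting material
2 | diethyl (4R,5R)-2,2-dibutyl-1,3,2-dioxastannolane-4,5-dicarboxylate | CCOC(=O)[C@@H]1O[Sn](CCCC)(CCCC)O[C@H]1C(=O)OCC | intermediate
3 | diethyl (2R,3R)-2-hydroxy-3-(PMB-oxy)butanedioate | CCOC(=O)[C@H](OCc1ccc(OC)cc1)[C@@H](O)C(=O)OCC | intermediate
4 | ethyl (2R,3S)-3,4-dihydroxy-2-(PMB-oxy)butanoate | CCOC(=O)[C@H](OCc1ccc(OC)cc1)[C@@H](O)CO | intermediate
5 | ethyl (2R,3S)-3-hydroxy-2-(PMB-oxy)-4-(pivaloyloxy)butanoate | CCOC(=O)[C@H](OCc1ccc(OC)cc1)[C@@H](O)COC(=O)C(C)(C)C | intermediate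
6 | ethyl (2R,3S)-2-(PMB-oxy)-4-(pivaloyloxy)-3-(TBS-oxy)butanoate | CCOC(=O)[C@H](OCc1ccc(OC)cc1)[C@@H](O[Si](C)(C)C(C)(C)C)COC(=O)C(C)(C)C | intermediate
7 | (2R,3S)-N-methoxy-N-methyl-2-(PMB-oxy)-4-(pivaloyloxy)-3-(TBS-oxy)butanamide | CON(C)C(=O)[C@H](OCc1ccc(OC)cc1)[C@@H](O[Si](C)(C)C(C)(C)C)COC(=O)C(C)(C)C | intermediate
8 | (2S,3R)-3-(PMB-oxy)-4-oxo-2-(TBS-oxy)pentyl pivalate | CC(=O)[C@H](OCc1ccc(OC)cc1)[C@@H](O[Si](C)(C)C(C)(C)C)COC(=O)C(C)(C)C | intermediate
9 | (3-bromopropoxy)(tert-butyl)dimethylsilane | CC(C)(C)[Si](C)(C)OCCCBr | starting material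
10 | [3-(TBS-oxy)propyl]triphenylphosphonium bromide | CC(C)(C)[Si](C)(C)OCCC[P+](c1ccccc1)(c1ccccc1)c1ccccc1.[Br-] | intermediate
11 | [3-(TBS-oxy)propylidene]triphenylphosphorane | CC(C)(C)[Si](C)(C)OCCC=P(c1ccccc1)(c1ccccc1)c1ccccc1 | intermediate
12 | (2S,3S,4Z)-4-methyl-3-(PMB-oxy)-2,7-bis(TBS-oxy)hept-4-en-1-yl pivalate | CC(C)(C)C(=O)OC[C@H](O[Si](C)(C)C(C)(C)C)[C@@H](OCc1ccc(OC)cc1)/C(C)=C\CCO[Si](C)(C)C(C)(C)C | intermediate
13 | (2S,3S,4Z)-4-methyl-3-(PMB-oxy)-2,7-bis(TBS-oxy)hept-4-en-1-ol | OC[C@H](O[Si](C)(C)C(C)(C)C)[C@@H](OCc1ccc(OC)cc1)/C(C)=C\CCO[Si](C)(C)C(C)(C)C | intermediate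
14 | (2R,3S,4Z)-4-methyl-3-(PMB-oxy)-2,7-bis(TBS-oxy)hept-4-enal | O=C[C@H](O[Si](C)(C)C(C)(C)C)[C@@H](OCc1ccc(OC)cc1)/C(C)=C\CCO[Si](C)(C)C(C)(C)C | intermediate
15 | methyl acrylate | C=CC(=O)OC | starting material
16 | methyl (4S,5S,6Z)-3-hydroxy-6-methyl-2-methylidene-5-(PMB-oxy)-4,9-bis(TBS-oxy)non-6-enoate (both C3 epimers) | COC(=O)C(=C)C(O)[C@H](O[Si](C)(C)C(C)(C)C)[C@@H](OCc1ccc(OC)cc1)/C(C)=C\CCO[Si](C)(C)C(C)(C)C | intermediate
17 | methyl (2Z,4S,5S,6Z)-2-(bromomethyl)-6-methyl-5-(PMB-oxy)-4,9-bis(TBS-oxy)nona-2,6-dienoate | COC(=O)/C(CBr)=C/[C@H](O[Si](C)(C)C(C)(C)C)[C@@H](OCc1ccc(OC)cc1)/C(C)=C\CCO[Si](C)(C)C(C)(C)C | intermediate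
18 | but-2-yn-1-ol | CC#CCO | starting material
19 | sodium 2,2-bis(2-methoxyethoxy)-3-methyl-2,5-dihydro-1,2-oxaaluminol-2-uide | CC1=CCO[Al-]1(OCCOC)OCCOC.[Na+] | intermediate
20 | (2Z)-3-iodobut-2-en-1-ol | C/C(I)=C/CO | intermediate
21 | (2Z)-3-iodobut-2-enal | C/C(I)=C/C=O | intermediate
22 | allylzinc bromide from 17 (zinc on the former bromomethyl carbon) | COC(=O)/C(C[Zn]Br)=C/[C@H](O[Si](C)(C)C(C)(C)C)[C@@H](OCc1ccc(OC)cc1)/C(C)=C\CCO[Si](C)(C)C(C)(C)C | intermediate
23 | methyl (3S,4R,5Z)-4-hydroxy-6-iodo-2-methylidene-3-[(1S,2S,3Z)-3-methyl-2-(PMB-oxy)-1,6-bis(TBS-oxy)hex-3-en-1-yl]hept-5-enoate | COC(=O)C(=C)[C@@H]([C@@H](O)/C=C(/C)I)[C@H](O[Si](C)(C)C(C)(C)C)[C@@H](OCc1ccc(OC)cc1)/C(C)=C\CCO[Si](C)(C)C(C)(C)C | intermediate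
24 | (4S,5R)-5-[(1Z)-2-iodoprop-1-en-1-yl]-3-methylidene-4-[(1S,2S,3Z)-3-methyl-2-(PMB-oxy)-1,6-bis(TBS-oxy)hex-3-en-1-yl]oxolan-2-one | C/C(I)=C/[C@@H]1OC(=O)C(=C)[C@@H]1[C@H](O[Si](C)(C)C(C)(C)C)[C@@H](OCc1ccc(OC)cc1)/C(C)=C\CCO[Si](C)(C)C(C)(C)C | intermediate
25 | (4S,5R)-4-[(1S,2S,3Z)-6-hydroxy-3-methyl-2-(PMB-oxy)-1-(TBS-oxy)hex-3-en-1-yl]-5-[(1Z)-2-iodoprop-1-en-1-yl]-3-methylideneoxolan-2-one | C/C(I)=C/[C@@H]1OC(=O)C(=C)[C@@H]1[C@H](O[Si](C)(C)C(C)(C)C)[C@@H](OCc1ccc(OC)cc1)/C(C)=C\CCO | intermediate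
26 | (3Z,5S,6S)-6-[(2R,3S)-2-[(1Z)-2-iodoprop-1-en-1-yl]-4-methylidene-5-oxooxolan-3-yl]-4-methyl-5-(PMB-oxy)-6-(TBS-oxy)hex-3-enal | C/C(I)=C/[C@@H]1OC(=O)C(=C)[C@@H]1[C@H](O[Si](C)(C)C(C)(C)C)[C@@H](OCc1ccc(OC)cc1)/C(C)=C\CC=O | intermediate
27 | alkenylchromium dichloride from 26 (chromium in place of iodine at C4) | C/C([Cr](Cl)Cl)=C/[C@@H]1OC(=O)C(=C)[C@@H]1[C@H](O[Si](C)(C)C(C)(C)C)[C@@H](OCc1ccc(OC)cc1)/C(C)=C\CC=O | intermediate
28 | (3S,6S,7S,8S,9S,1(10)Z,4Z)-3-hydroxy-9-(PMB-oxy)-8-(TBS-oxy)germacra-1(10),4,11(13)-trien-12,6-olide | C=C1C(=O)O[C@H]2/C=C(/C)[C@@H](O)C/C=C(/C)[C@H](OCc3ccc(OC)cc3)[C@@H](O[Si](C)(C)C(C)(C)C)[C@@H]12 | intermediate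
29 | (3S,6S,7S,8S,9S,1(10)Z,4Z)-3-acetoxy-9-(PMB-oxy)-8-(TBS-oxy)germacra-1(10),4,11(13)-trien-12,6-olide | C=C1C(=O)O[C@H]2/C=C(/C)[C@@H](OC(C)=O)C/C=C(/C)[C@H](OCc3ccc(OC)cc3)[C@@H](O[Si](C)(C)C(C)(C)C)[C@@H]12 | intermediate
30 | (3S,6S,7S,8S,9S,1(10)Z,4Z)-3-acetoxy-9-hydroxy-8-(TBS-oxy)germacra-1(10),4,11(13)-trien-12,6-olide | C=C1C(=O)O[C@H]2/C=C(/C)[C@@H](OC(C)=O)C/C=C(/C)[C@H](O)[C@@H](O[Si](C)(C)C(C)(C)C)[C@@H]12 | intermediate
31 | tiglic acid | C/C=C(\C)C(=O)O | starting material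
32 | (2E)-2-methylbut-2-en-1-ol | C/C=C(\C)CO | intermediate
33 | [(2R,3R)-2,3-dimethyloxiran-2-yl]methanol | OC[C@@]1(C)O[C@@H]1C | intermediate
34 | (2S,3R)-2,3-dimethyloxirane-2-carboxylic acid | OC(=O)[C@@]1(C)O[C@@H]1C | intermediate
35 | (2S,3R)-2,3-dimethyloxirane-2-carboxylic 2,4,6-trichlorobenzoic anhydride | O=C(OC(=O)c1c(Cl)cc(Cl)cc1Cl)[C@@]1(C)O[C@@H]1C | intermediate
36 | (3S,6S,7S,8S,9S,1(10)Z,4Z)-3-acetoxy-9-{[(2S,3R)-2,3-dimethyloxiran-2-yl]carbonyloxy}-8-(TBS-oxy)germacra-1(10),4,11(13)-trien-12,6-olide | C=C1C(=O)O[C@H]2/C=C(/C)[C@@H](OC(C)=O)C/C=C(/C)[C@H](OC(=O)[C@@]3(C)O[C@@H]3C)[C@@H](O[Si](C)(C)C(C)(C)C)[C@@H]12 | intermediate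
37 | (3S,6S,7R,8S,9S,1(10)Z,4Z)-3-acetoxy-8-hydroxy-9-{[(2S,3R)-2,3-dimethyloxiran-2-yl]carbonyloxy}germacra-1(10),4,11(13)-trien-12,6-olide | C=C1C(=O)O[C@H]2/C=C(/C)[C@@H](OC(C)=O)C/C=C(/C)[C@H](OC(=O)[C@@]3(C)O[C@@H]3C)[C@@H](O)[C@@H]12 | target

Total step count: 25.
Longest linear sequence: 19 steps (steps 1–6, 8–12, 15–20, 24, 25, from diethyl L-tartrate).

Steps most likely to fail

1. Step 18 (ring closure). The addition may show poor facial selectivity at the C3 aldehyde, so that the wrong C3 configuration is formed in part or in the main. The fallback sets out from 26 and accepts the cyclisation as a C3 mixture that contains the 3R epimer of 28 F1. The mixture would be oxidised with Dess–Martin periodinane (NaHCO3, CH2Cl2) to the C3 ketone of ring A F2. C3 would then be set by reagent control in a Corey–Bakshi–Shibata reduction with the (R)-methyl oxazaborolidine and catecholborane in toluene at −78 °C. The alkenyl side acts as the larger group, which should give 3S, and catecholborane should spare the methylene lactone. The route is rejoined at 28.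

2. Step 15 (allylation and lactone closure). The open zinc-mediated addition may lose the syn relationship (trans lactone) or show poor facial selectivity at C7 relative to C8. The fallback sets out from 16. Acetylation (Ac2O, pyridine, DMAP) would give the allylic acetate F3. Palladium-catalysed borylation (B2pin2, Pd2(dba)3, DMSO, rt) should convert it into the E-configured pinacol allylboronate F4, which has the same geometry as 17 (C8 trans to the ester). Uncatalysed allylboration of 21 in toluene at about 70 °C, followed by PPTS in CH2Cl2, should give the cis lactone. The closed six-membered boron transition state transmits the alkene geometry stereospecifically and holds the C8 substituents closer to the reacting centre. The route is rejoined at 24.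

3. Step 11 (Baylis–Hillman reaction). Conversion of the hindered α-silyloxy aldehyde may be slow, with epimerisation at C8 during long exposure to the amine. The fallback sets out from 14 and replaces amine catalysis by a preformed nucleophile. Methyl propiolate (C#CC(=O)OC) would be treated with iBu2AlH and N-methylmorpholine N-oxide in THF at 0 °C to give diisobutyl[1-(methoxycarbonyl)ethenyl]aluminium F5. Its 1,2-addition to 14 at 0 °C should give the same hydroxy ester within hours and without base. The route is rejoined at 16.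

Further compounds
F1 | step 18 | (3R,6S,7S,8S,9S,1(10)Z,4Z)-3-hydroxy-9-(PMB-oxy)-8-(TBS-oxy)germacra-1(10),4,11(13)-trien-12,6-olide | C=C1C(=O)O[C@H]2/C=C(/C)[C@H](O)C/C=C(/C)[C@H](OCc3ccc(OC)cc3)[C@@H](O[Si](C)(C)C(C)(C)C)[C@@H]12
F2 | step 18 | (6S,7S,8S,9S,1(10)Z,4Z)-3-oxo-9-(PMB-oxy)-8-(TBS-oxy)germacra-1(10),4,11(13)-trien-12,6-olide | C=C1C(=O)O[C@H]2/C=C(/C)C(=O)C/C=C(/C)[C@H](OCc3ccc(OC)cc3)[C@@H](O[Si](C)(C)C(C)(C)C)[C@@H]12
F3 | step 15 | methyl (4R,5S,6Z)-3-acetoxy-6-methyl-2-methylidene-5-(PMB-oxy)-4,9-bis(TBS-oxy)non-6-enoate (both C3 epimers) | COC(=O)C(=C)C(OC(C)=O)[C@H](O[Si](C)(C)C(C)(C)C)[C@@H](OCc1ccc(OC)cc1)/C(C)=C\CCO[Si](C)(C)C(C)(C)C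
F4 | step 15 | methyl (2E,4S,5S,6Z)-6-methyl-5-(PMB-oxy)-2-[(4,4,5,5-tetramethyl-1,3,2-dioxaborolan-2-yl)methyl]-4,9-bis(TBS-oxy)nona-2,6-dienoate | COC(=O)/C(CB1OC(C)(C)C(C)(C)O1)=C/[C@H](O[Si](C)(C)C(C)(C)C)[C@@H](OCc1ccc(OC)cc1)/C(C)=C\CCO[Si](C)(C)C(C)(C)C
F5 | step 11 | diisobutyl[1-(methoxycarbonyl)ethenyl]aluminium | COC(=O)C(=C)[Al](CC(C)C)CC(C)C
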